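**Retrosynthetic overview**
- Last bonds: the ester C–O (primary allylic alcohol + (2E)-3-methylpent-2-enoic acid) and the 2-methylprop-1-enyl group (from a vinyl group by cross-metathesis with 2-methylbut-2-ene).
- The only ring, the butyrolactone, is closed late in one operation: C2–C3 and C2–O1 by palladium-catalysed cyclocarbonylation of a 3-yne-1,2-diol; syn addition fixes the 3E alkylidene.
- Key C–C bond C4–C5 (the two oxygen-bearing carbons): a conjugated ynal (C4) is attacked by a chiral α-hydroxyallyl carbanion equivalent (C5, umpolung of an acrolein-type carbonyl carbon, used as an (E)-γ-silylallylborane). This sets both stereocentres as the anti diol.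
- Ynal from an allylic bromide, 1,3-dilithiopropyne and DMF; the bromide from nerol (supplies 2Z) by SeO2 oxidation of the E-methyl group (supplies 6E).

Assumption: (2E)-3-methylpent-2-enoic acid, allyl(diisopropylamino)dimethylsilane and (+)-B-methoxydiisopinocampheylborane are bought as such; lactone atoms are counted O1, C2 (C=O), C3, C4, C5.

**Step 1**
Reactants: 1 nerol, (2Z)-3,7-dimethylocta-2,6-dien-1-ol
Product: 2 tert-butyl{[(2Z)-3,7-dimethylocta-2,6-dien-1-yl]oxy}dimethylsilane
Conditions: TBSCl, imidazole, CH2Cl2, 0 °C to rt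
Reagents that add atoms: tert-butyl(chloro)dimethylsilane, CC(C)(C)[Si](C)(C)Cl
Why: Standard silylation of the primary allylic alcohol (imidazole-assisted substitution at silicon); no stereocentre is made and the 2Z alkene is untouched.

**Step 2**
Reactants: 2 tert-butyl{[(2Z)-3,7-dimethylocta-2,6-dien-1-yl]oxy}dimethylsilane
Product: 3 (2E,6Z)-8-{[tert-butyl(dimethyl)silyl]oxy}-2,6-dimethylocta-2,6-dien-1-ol
Conditions: SeO2 (20 mol%), t-BuOOH (70% aq., 2.5 equiv), salicylic acid (10 mol%), CH2Cl2, rt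
Reagents that add atoms: tert-butyl hydroperoxide, CC(C)(C)OO
Why: Sharpless-type catalytic SeO2 allylic oxidation (ene reaction, then [2,3]-sigmatropic shift) attacks the more electron-rich distal trisubstituted alkene at its E-methyl group and gives the (E)-allylic alcohol, while the 2Z alkene, deactivated by its allylic oxygen, stays put.

**Step 3**
Reactants: 3 (2E,6Z)-8-{[tert-butyl(dimethyl)silyl]oxy}-2,6-dimethylocta-2,6-dien-1-ol
Product: 4 {[(2Z,6E)-8-bromo-3,7-dimethylocta-2,6-dien-1-yl]oxy}(tert-butyl)dimethylsilane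
Conditions: CBr4, PPh3, CH2Cl2, −20 to 0 °C
Reagents that add atoms: carbon tetrabromide, BrC(Br)(Br)Br
Why: Appel bromination, an SN2 displacement of the oxyphosphonium group at the primary allylic carbon without allylic shift; the silyl ether is inert.

**Step 4**
Reactants: 4 {[(2Z,6E)-8-bromo-3,7-dimethylocta-2,6-dien-1-yl]oxy}(tert-butyl)dimethylsilane; 5 3-bromoprop-1-yne (propargyl bromide)
Product: 8 (6E,10Z)-12-{[tert-butyl(dimethyl)silyl]oxy}-6,10-dimethyldodeca-6,10-dien-2-ynal, via 1,3-dilithiopropyne 6 (not isolated), via lithium alkynide 7 (not isolated)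
Conditions: 5 (1.6 equiv), n-BuLi (3.2 equiv), TMEDA, Et2O–hexane, −78 °C; then 4, −78 to −20 °C; then DMF, −78 to 0 °C; poured into cold aq. KH2PO4
Reagents that add atoms: N,N-dimethylformamide, CN(C)C=O
Why: Hooz-type propargylation, in which the sp3 carbanion end of the propyne dianion displaces the allylic bromide (SN2), the surviving lithium alkynide is formylated by DMF (Bouveault-type) and the phosphate quench frees the ynal without conjugate addition of dimethylamine.

**Step 5**
Reactants: 8 (6E,10Z)-12-{[tert-butyl(dimethyl)silyl]oxy}-6,10-dimethyldodeca-6,10-dien-2-ynal; 9 allyl(diisopropylamino)dimethylsilane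
Product: 13 (2Z,6E,12S,13R)-3,7-dimethylpentadeca-2,6,14-trien-10-yne-1,12,13-triol, via silylallylborane 10 (not isolated), via borinate adduct 11 (not isolated), via silyl ether diol 12 (not isolated)
Conditions: 9, n-BuLi, TMEDA, Et2O, 0 °C; (+)-Ipc2BOMe, −78 °C; BF3·OEt2, −78 °C; then 8, −78 °C; then 30% H2O2, KF, KHCO3, THF–MeOH, rt; then TBAF, THF, rt
Reagents that add atoms: hydrogen peroxide, OO
Why: Barrett-type asymmetric α-hydroxyallylation (allylboration, then Tamao oxidation): the future carbinol carbon C13, which as a carbonyl-level carbon would itself be an electrophile, is delivered as the nucleophilic γ-carbon of a chiral (E)-γ-silylallylborane to the ynal carbonyl through a chair transition state, so the E geometry gives the anti relationship, the (−)-α-pinene-derived isopinocampheyl groups direct attack to the Re face of the ynal (12S), H2O2/KF turns C–Si into C–OH with retention (13R), and TBAF then removes the silyl ether.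

**Step 6**
Reactants: 13 (2Z,6E,12S,13R)-3,7-dimethylpentadeca-2,6,14-trien-10-yne-1,12,13-triol
Product: 14 (3E,4S,5R)-5-ethenyl-4-hydroxy-3-[(4E,8Z)-10-hydroxy-4,8-dimethyldeca-4,8-dien-1-ylidene]oxolan-2-one
Conditions: PdCl2(PPh3)2 (5 mol%), SnCl2 (5 mol%), CO (7 atm), MeCN, 65 °C
Reagents that add atoms: carbon monoxide, [C-]#[O+]
Why: Norton-type palladium-catalysed cyclocarbonylation of a homopropargylic alcohol: the alkoxycarbonyl group on divalent palladium formed at the C13 hydroxyl adds syn across the alkyne in the 5-exo mode and protonolysis of the vinyl–palladium bond with retention leaves H cis and the chain trans to the carbonyl (3E), while the propargylic C12 hydroxyl could only close a four-membered ring and stays free; both stereocentres are untouched.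

**Step 7**
Reactants: 14 (3E,4S,5R)-5-ethenyl-4-hydroxy-3-[(4E,8Z)-10-hydroxy-4,8-dimethyldeca-4,8-dien-1-ylidene]oxolan-2-one; 15 2-methylbut-2-ene
Product: 16 (3E,4S,5R)-4-hydroxy-3-[(4E,8Z)-10-hydroxy-4,8-dimethyldeca-4,8-dien-1-ylidene]-5-(2-methylprop-1-en-1-yl)oxolan-2-one
Conditions: 15 (large excess, co-solvent), second-generation Grubbs catalyst RuCl2(=CHPh)(H2IMes)(PCy3) (5 mol%), CH2Cl2, 25 °C
Reagents that add atoms: none
Why: Olefin cross-metathesis, in which only the monosubstituted vinyl group engages the ruthenium carbene and exchanges its CH2 terminus for CMe2 (propene is lost), the trisubstituted and the conjugated alkylidene double bonds being too hindered or electron-poor; the stereocentres are untouched.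

**Step 8**
Reactants: 16 (3E,4S,5R)-4-hydroxy-3-[(4E,8Z)-10-hydroxy-4,8-dimethyldeca-4,8-dien-1-ylidene]-5-(2-methylprop-1-en-1-yl)oxolan-2-one; 17 (2E)-3-methylpent-2-enoic acid
Product: 18 (2Z,6E,10E)-10-[(4S,5R)-4-hydroxy-5-(2-methylprop-1-en-1-yl)-2-oxooxolan-3-ylidene]-3,7-dimethyldeca-2,6-dien-1-yl (2E)-3-methylpent-2-enoate (CNP0181153.1)
Conditions: 17 (1.05 equiv), DCC, DMAP (10 mol%), CH2Cl2, −20 to 0 °C
Reagents that add atoms: none
Why: Steglich esterification, in which the unhindered primary allylic hydroxyl is acylated far faster than the hindered secondary C4 hydroxyl at low temperature with about one equivalent of acid; the E-enoate and all stereocentres are retained.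

**Compound list**
1 | nerol, (2Z)-3,7-dimethylocta-2,6-dien-1-ol | OC/C=C(/C)CCC=C(C)C | starting material
2 | tert-butyl{[(2Z)-3,7-dimethylocta-2,6-dien-1-yl]oxy}dimethylsilane | CC(C)(C)[Si](C)(C)OC/C=C(/C)CCC=C(C)C | intermediate
3 | (2E,6Z)-8-{[tert-butyl(dimethyl)silyl]oxy}-2,6-dimethylocta-2,6-dien-1-ol | CC(C)(C)[Si](C)(C)OC/C=C(/C)CC/C=C(\C)CO | intermediate
4 | {[(2Z,6E)-8-bromo-3,7-dimethylocta-2,6-dien-1-yl]oxy}(tert-butyl)dimethylsilane | CC(C)(C)[Si](C)(C)OC/C=C(/C)CC/C=C(\C)CBr | intermediate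
5 | 3-bromoprop-1-yne (propargyl bromide) | C#CCBr | starting material
6 | 1,3-dilithiopropyne | [Li]CC#C[Li] | intermediate
7 | lithium (5E,9Z)-11-{[tert-butyl(dimethyl)silyl]oxy}-5,9-dimethylundeca-5,9-dien-1-yn-1-ide | CC(C)(C)[Si](C)(C)OC/C=C(/C)CC/C=C(\C)CCC#C[Li] | intermediate
8 | (6E,10Z)-12-{[tert-butyl(dimethyl)silyl]oxy}-6,10-dimethyldodeca-6,10-dien-2-ynal | CC(C)(C)[Si](C)(C)OC/C=C(/C)CC/C=C(\C)CCC#CC=O | intermediate
9 | allyl(diisopropylamino)dimethylsilane | C=CC[Si](C)(C)N(C(C)C)C(C)C | starting material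
10 | [(2E)-3-{[di(propan-2-yl)amino]dimethylsilyl}prop-2-en-1-yl]bis[(1S,2R,3S,5S)-2,6,6-trimethylbicyclo[3.1.1]heptan-3-yl]borane (isopinocampheyl groups from (−)-α-pinene) | B(C/C=C/[Si](C)(C)N(C(C)C)C(C)C)([C@H]1C[C@H]2C[C@@H]([C@@H]1C)C2(C)C)[C@H]1C[C@H]2C[C@@H]([C@@H]1C)C2(C)C | intermediate
11 | (3R,4S,9E,13Z)-15-{[tert-butyl(dimethyl)silyl]oxy}-3-{[di(propan-2-yl)amino]dimethylsilyl}-9,13-dimethylpentadeca-1,9,13-trien-5-yn-4-yl bis[(1S,2R,3S,5S)-isopinocampheyl]borinate | CC(C)(C)[Si](C)(C)OC/C=C(/C)CC/C=C(\C)CCC#C[C@H](OB([C@H]1C[C@H]2C[C@@H]([C@@H]1C)C2(C)C)[C@H]1C[C@H]2C[C@@H]([C@@H]1C)C2(C)C)[C@H]([Si](C)(C)N(C(C)C)C(C)C)C=C | intermediate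
12 | (3R,4S,9E,13Z)-15-{[tert-butyl(dimethyl)silyl]oxy}-9,13-dimethylpentadeca-1,9,13-trien-5-yne-3,4-diol | CC(C)(C)[Si](C)(C)OC/C=C(/C)CC/C=C(\C)CCC#C[C@H](O)[C@H](O)C=C | intermediate
13 | (2Z,6E,12S,13R)-3,7-dimethylpentadeca-2,6,14-trien-10-yne-1,12,13-triol | OC/C=C(/C)CC/C=C(\C)CCC#C[C@H](O)[C@H](O)C=C | intermediate
14 | (3E,4S,5R)-5-ethenyl-4-hydroxy-3-[(4E,8Z)-10-hydroxy-4,8-dimethyldeca-4,8-dien-1-ylidene]oxolan-2-one | OC/C=C(/C)CC/C=C(\C)CC/C=C1/C(=O)O[C@H](C=C)[C@H]1O | intermediate
15 | 2-methylbut-2-ene | CC=C(C)C | starting material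
16 | (3E,4S,5R)-4-hydroxy-3-[(4E,8Z)-10-hydroxy-4,8-dimethyldeca-4,8-dien-1-ylidene]-5-(2-methylprop-1-en-1-yl)oxolan-2-one | OC/C=C(/C)CC/C=C(\C)CC/C=C1/C(=O)O[C@H](C=C(C)C)[C@H]1O | intermediate
17 | (2E)-3-methylpent-2-enoic acid | CC/C(C)=C/C(=O)O | starting material
18 | (2Z,6E,10E)-10-[(4S,5R)-4-hydroxy-5-(2-methylprop-1-en-1-yl)-2-oxooxolan-3-ylidene]-3,7-dimethyldeca-2,6-dien-1-yl (2E)-3-methylpent-2-enoate | CC/C(C)=C/C(=O)OC/C=C(/C)CC/C=C(\C)CC/C=C1/C(=O)O[C@H](C=C(C)C)[C@H]1O | target

**Step count and risks**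
Total steps: 8. Longest linear sequence: 8 (1 to 18).

Step 4 is at risk because the propyne dianion is capricious (incomplete metalation, allenic or doubly alkylated by-products) and the ynal is sensitive to the amine set free on work-up. The fallback sets out from 4 and builds the ynal stepwise through a monoanion. Compound 4 is alkylated with 3-lithio-1-(trimethylsilyl)propyne (from 1-(trimethylsilyl)propyne, n-BuLi, THF, −78 °C) to give tert-butyl(dimethyl){[(2Z,6E)-3,7-dimethyl-11-(trimethylsilyl)undeca-2,6-dien-10-yn-1-yl]oxy}silane F1. The alkynyl silyl group is removed (K2CO3, MeOH) to give the terminal alkyne tert-butyl{[(2Z,6E)-3,7-dimethylundeca-2,6-dien-10-yn-1-yl]oxy}dimethylsilane F2. Deprotonation and formylation (n-BuLi, then DMF, −78 °C, phosphate quench) come back to the route at 8.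

Step 5, the key step, is at risk because enantio- and diastereoselectivity of the isopinocampheyl borane with a linear conjugated ynal are not assured, and the β-hydroxysilane can undergo Peterson elimination before it is oxidised. The fallback sets out from 8 and replaces the stoichiometric chiral borane by catalytic carbonyl (α-acyloxy)allylation under transfer hydrogenation. Conditions: 3,3-bis(benzoyloxy)prop-1-ene, [Ir(cod)Cl]2, SEGPHOS (the antipode that gives the 3R,4S isomer), 4-cyano-3-nitrobenzoic acid, K3PO4, propan-2-ol, THF, 90 °C. The acrolein-derived π-allyliridium again carries the future carbinol carbon as the nucleophile and gives the anti monobenzoate (3R,4S,9E,13Z)-15-{[tert-butyl(dimethyl)silyl]oxy}-4-hydroxy-9,13-dimethylpentadeca-1,9,13-trien-5-yn-3-yl benzoate F3 with the oxygen already in place. K2CO3/MeOH and then TBAF remove benzoate and silyl ether, and the route is rejoined at 13.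

Step 6 is at risk because electrophilic divalent palladium can cycloisomerise the 3-yne-1,2-diol to a furan, and the acid formed in the cycle can ionise the allylic alcohols. The fallback sets out from 13 and makes the lactone from a vinyl iodide under basic conditions. Hydroxyl-directed syn hydrostannation (Bu3SnH, Mo(CO)3(CNt-Bu)3 cat., THF, 55 °C) puts tin on the alkyne carbon next to the propargylic carbinol and gives (2Z,6E,10E,12R,13R)-3,7-dimethyl-11-(tributylstannyl)pentadeca-2,6,10,14-tetraene-1,12,13-triol F4. Iodine (I2, CH2Cl2, 0 °C) replaces tin with retention and gives (2Z,6E,10E,12R,13R)-11-iodo-3,7-dimethylpentadeca-2,6,10,14-tetraene-1,12,13-triol F5. Carbonylative lactonisation (Pd(PPh3)4, CO 1 atm, Et3N, THF, 50 °C; zerovalent palladium inserts into C–I, CO inserts, the C13 hydroxyl captures the acyl) returns to the route at 14 with the same 3E geometry.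

**Further compounds**
F1 | step 4 | tert-butyl(dimethyl){[(2Z,6E)-3,7-dimethyl-11-(trimethylsilyl)undeca-2,6-dien-10-yn-1-yl]oxy}silane | CC(C)(C)[Si](C)(C)OC/C=C(/C)CC/C=C(\C)CCC#C[Si](C)(C)C
F2 | step 4 | tert-butyl{[(2Z,6E)-3,7-dimethylundeca-2,6-dien-10-yn-1-yl]oxy}dimethylsilane | CC(C)(C)[Si](C)(C)OC/C=C(/C)CC/C=C(\C)CCC#C
F3 | step 5 | (3R,4S,9E,13Z)-15-{[tert-butyl(dimethyl)silyl]oxy}-4-hydroxy-9,13-dimethylpentadeca-1,9,13-trien-5-yn-3-yl benzoate | CC(C)(C)[Si](C)(C)OC/C=C(/C)CC/C=C(\C)CCC#C[C@H](O)[C@H](OC(=O)c1ccccc1)C=C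
F4 | step 6 | (2Z,6E,10E,12R,13R)-3,7-dimethyl-11-(tributylstannyl)pentadeca-2,6,10,14-tetraene-1,12,13-triol | OC/C=C(/C)CC/C=C(\C)CC/C=C(/[Sn](CCCC)(CCCC)CCCC)[C@H](O)[C@H](O)C=C
F5 | step 6 | (2Z,6E,10E,12R,13R)-11-iodo-3,7-dimethylpentadeca-2,6,10,14-tetraene-1,12,13-triol | OC/C=C(/C)CC/C=C(\C)CC/C=C(/I)[C@H](O)[C@H](O)C=C
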